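## Structural features

Serpyllin (14) is an achiral flavone in which benzene ring A is fused along C4a–C8a to the 4-pyranone ring C, and the 2,3,4-trimethoxyphenyl ring B is attached by the single bond C2–C1'. It has no stereocentre and no configured double bond, so no stereocentres stand next to each other and nothing stereochemical has to be set. Ring A is fully differentiated, with a free 5-OH hydrogen-bonded to the C4 carbonyl, hydrogen at C6 and methoxy groups at C7 and C8, while ring B carries three contiguous methoxy groups and an activated free position at C5'. The fragile points are the aryl methyl ethers toward Lewis acids, the quinol-like pair of the 5-OH and the C8 oxygen toward oxidation, and the 5,7,8-pattern toward Wessely–Moser isomerisation to the 5,6,7-pattern whenever ring C can reopen in strong acid. The real difficulty is therefore regiochemical: one phenol among five methyl ethers, oxygen at C8 and not at C6, and closure of ring C onto the correct ortho oxygen. The key step exploits the fact that the oxygens at C5, C7 and C8a alternate around ring A like the carbonyl carbons of a poly-β-carbonyl chain, that C4a is the acylated carbon between two of them, and that C2–C3–C4 is a dehydrated 1,3-diketone. The 7-OMe coincides with the enol ether of a 4-methoxy-2-pyranone, so that ring can deliver C5 to C8a with all three oxygens as a masked, already O-methylated chain end, and the C8 oxygen, the only one outside the alternating pattern, sits para to the 5-OH where a phenol-directed oxidation can reach it.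

## Logic of the disconnections

14 to 13: the O–CH3 bond at O8 is cut. In 13 the 8-OH is the only phenol not held in the hydrogen bond to the C4 carbonyl, so the last methyl group can be placed without any protecting group. The gain is that the two ring A hydroxyls never have to be told apart earlier. The forward step must use about one equivalent of methylating agent under weak base and exclude air, because 13 is a quinol.

13 to 11: the C8–O bond is cut. This oxygen is the only one that does not belong to the alternating pattern, and it lies para to the 5-OH, which is the position an Elbs persulfate oxidation addresses, by way of 12. The gain is that 11 carries exactly the triketide oxygen pattern. The forward step must be para-selective and phenoxide-specific so that ring B is left alone, and the acid hydrolysis of 12 must not reopen ring C.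

11 to 8 (key disconnection): O1–C2 is cut first, which gives 10, and then C4a–C8a, which gives the open ester 9 and, after relactonisation, 8. Ring A of 11 is an acylphloroglucinol mono-methyl ether, the retron of a Claisen folding, and the methyl ether is already supplied by the pyranone. In 9 the ester and the chain are cis on the enol-ether double bond, and because the methoxy oxygen outranks the chain carbon this geometry is (2E). The gain is that both rings are traded for a linear chain on a monocyclic pyranone, and that the two phenols of 10 are equivalent, so ring C can close in only one way. The forward step must fold in the Claisen mode (C4a onto the ester) and not in the aldol mode (C6 onto the aryl ketone).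

8 to 6 and 3: the bond between the terminal methylene and the aryl ketone carbon (later C3–C2) is cut as a retro-Claisen of the 1,3-diketone. The terminal methyl of 6 is not its most acidic position. The methylene between the ring and the ketone is deprotonated first, so the terminal carbon has to be reached through the dianion 7 and not through a mono-enolate. The N-methoxy-N-methylamide function of 3 keeps the adduct tetrahedral until the quench, so the acidic product cannot consume 7. The gain is that ring B arrives intact from 1. The forward step needs complete double deprotonation at low temperature and a mild, cold quench.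

6 to 4: the bond between the exocyclic methylene and the acetyl carbonyl (later C4a–C4) is cut. The 6-methyl group of 4 is vinylogously activated by the lactone carbonyl and is lithiated laterally to 5, which is acetylated with N-methoxy-N-methylacetamide. The gain is a commercial pyranone as the source of five ring A carbons. The forward step must deprotonate the methyl group without base attack on the ring.

3 to 1: the amide C–N bond is cut. The acid 1 is activated as 2 and condensed with N,O-dimethylhydroxylamine, which is a routine operation and places no special demand.

## Other disconnections considered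

Alternative 1: The cut runs through C2–C3 and C3–C4, so C3 is removed and ring C contracts to a furanone. In the forward direction the coumaranone A1 would be silylated to the siloxybenzofuran A2. Dichlorocarbene from CHCl3 and KOtBu would then cyclopropanate the C2=C3 enol-ether bond, and electrocyclic opening with loss of chloride and of the silyl group would give the 3-chloroflavone A3, a Ciamician–Dennstedt-type one-carbon insertion.
- In its favour: all three ring A oxygens, the C8 oxygen included, would be in place before the key step, and the ring expansion has no competing mode of closure. On both points it is the better plan, since it needs no late C–H oxidation and carries no folding ambiguity.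
- Against it here: A1 is a hexa-oxygenated 2-arylcoumaranone that would itself take an estimated three to four steps and is prone to oxidation at C2. A3 carries a chlorine at C3 that must be removed reductively without touching C2=C3. The 5-OMe must then be cleaved selectively among six methyl ethers.
- Comparison: on structure the two plans are equal in creating no lasting stereocentre. On mechanism the alternative is more predictable. On step economy it is worse, with an estimated eight steps or more against six.

Alternative 2: The cut runs through ring B at C5'–C6' and C1'–C2'. In the forward direction Pd2(dba)3 with tri(2-furyl)phosphine, a zerovalent palladium catalyst, would couple the chlorocyclobutenone A4 with the vinylstannane A5 in a Stille reaction. Thermal four-electron ring opening and six-electron ring closure would then build ring B as the 2'-phenol A6.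
- In its favour: the conditions are neutral and mild, and the contiguous 2',3',4'-oxygenation is built without regiochemical doubt. On functional-group tolerance of the key step it is the better plan.
- Against it here: ring B is the easy part of the target and is available intact in commercial 1, so building it de novo buys nothing. The whole ring A problem (5,7,8-pattern, free 5-OH) is moved into A5, which would need a complete chromone synthesis plus a stannylvinyl group. A6 would still require methylation of the 2'-OH and selective cleavage of the 5-OMe, and stoichiometric tin waste is produced.
- Comparison: on structure it is equal in being free of stereochemical issues. On mechanism it is well behaved. On step economy it is clearly worse, with an estimated nine or more steps.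

Alternative 3: The cut runs through O1–C8a, C4a–C4 and O1–C2. In the forward direction CsF would release the aryne A8 from the silyl triflate A7 in the presence of the arylpropiolic acid A9. The carboxylate oxygen would add to the aryne carbon remote from the 3-methoxy group, the aryl anion would take over the acyl group, and the resulting phenoxide would close onto the ynone to give A10.
- In its favour: two fragments of similar size would give the complete flavone in one operation, so on convergence it is the better plan. The regiochemistry is governed by the methoxy group next to the aryne, and there is no competing folding mode.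
- Against it here: A10 has a 5-OMe and no C8 oxygen. Selective demethylation would convert it into 11 of the chosen route, so the Elbs oxidation and the final methylation would still be needed and one step is added, not saved. A7 would take an estimated three to four steps and A9 one to two. Protonation of the aryl anion and decarboxylation of A9 are plausible side paths.
- Comparison: on structure it is equal. On mechanism it is arguably more secure than the folding. On step economy it is worse (an estimated eight to ten steps against six) and it reaches the same weakest step.

Key step: step 4

Remark: the polycarbonyl compounds 8, 9 and 10 are written as keto tautomers; in solution they will be largely enolised or metal-chelated, which does not change their connectivity.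

## Route

Step 1
Reactants: 1 2,3,4-trimethoxybenzoic acid
Product: 3 N,2,3,4-tetramethoxy-N-methylbenzamide, via acyl imidazole 2 (not isolated)
Conditions: CDI, CH2Cl2, rt; then MeNH(OMe)·HCl, rt
Reagents that add atoms: N,O-dimethylhydroxylamine hydrochloride, CNOC.Cl; 1,1'-carbonyldiimidazole, O=C(n1ccnc1)n1ccnc1 (its imidazole is carried only by intermediate 2)
Why: Activation of the acid as the acyl imidazole and aminolysis is a standard Weinreb amide synthesis; the amide is chosen because its tetrahedral adduct survives until the quench in step 3.

Step 2
Reactants: 4 4-methoxy-6-methyl-2H-pyran-2-one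
Product: 6 4-methoxy-6-(2-oxopropyl)-2H-pyran-2-one, via lithiated pyranone 5 (not isolated)
Conditions: LiN(iPr)2 (1.1 equiv), THF, −78 °C; MeC(O)N(OMe)Me, −78 to −40 °C; cold 1 M HCl quench
Reagents that add atoms: N-methoxy-N-methylacetamide, CC(=O)N(C)OC; lithium diisopropylamide, CC(C)N([Li])C(C)C (its lithium is carried only by intermediate 5)
Why: Lateral lithiation of the vinylogously activated 6-methyl group followed by Weinreb ketone synthesis; the chelated tetrahedral adduct releases the more acidic ketone only on quench, so it cannot protonate 5.

Step 3
Reactants: 6 4-methoxy-6-(2-oxopropyl)-2H-pyran-2-one; 3 N,2,3,4-tetramethoxy-N-methylbenzamide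
Product: 8 4-methoxy-6-[2,4-dioxo-4-(2,3,4-trimethoxyphenyl)butyl]-2H-pyran-2-one, via dilithium dianion 7 (not isolated)
Conditions: LiN(iPr)2 (2.2 equiv), THF, −78 to −20 °C; 3, −78 to 0 °C; cold 1 M HCl quench
Reagents that add atoms: lithium diisopropylamide, CC(C)N([Li])C(C)C (its lithium is carried only by intermediate 7)
Why: Hauser–Harris 1,3-dianion chemistry: the first equivalent of base removes the acidic ring-flanked methylene proton, the second the terminal methyl proton, and the dianion reacts at the last-formed terminal carbanion; acylation by the Weinreb amide stops at the ketone stage and gives the 1,3-diketone on quench.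

Step 4
Reactants: 8 4-methoxy-6-[2,4-dioxo-4-(2,3,4-trimethoxyphenyl)butyl]-2H-pyran-2-one
Product: 11 5-hydroxy-7-methoxy-2-(2,3,4-trimethoxyphenyl)-4H-chromen-4-one, via ring-opened enoate 9 (not isolated), via diketone 10 (not isolated)
Conditions: Mg(OMe)2 (excess), MeOH, reflux; then conc. HCl, AcOH, 90 °C
Reagents that add atoms: magnesium methoxide, CO[Mg]OC (its methoxy group is carried only by intermediate 9 and leaves again as methanol)
Why: Methoxide from Mg(OMe)2 adds to the lactone carbonyl of 8 and opens the 2-pyranone to the magnesium-chelated (2E)-enoate 9, in which the ester and the trioxo chain remain cis on the enol-ether double bond. The C4a carbanion, flanked by the C5 and C4 carbonyls (flavone numbering), attacks the ester in a 6-exo-trig Claisen condensation (C4a–C8a), and loss of methoxide with enolisation aromatises ring A to the acylphloroglucinol 10. Acid then closes ring C by 6-exo-trig addition of a phenol to the aryl ketone and dehydration (O1–C2). The closest known reaction type is the Mg(OMe)2-induced rearrangement of 6-(2-oxoalkyl)-4-methoxy-2-pyranones to 2,6-dihydroxy-4-methoxyphenyl ketones, joined to the acid cyclodehydration of o-hydroxyaryl 1,3-diketones that ends a Baker–Venkataraman flavone synthesis. No stereocentre is created. The selectivity needed is Claisen folding over aldol closure of C6 onto the aryl ketone C2 and over addition–elimination of C3 at C7; magnesium chelation of the 1,3-dicarbonyl units, the cis ester geometry inherited from the ring, and the poor acceptor quality of the 2,3,4-trimethoxybenzoyl ketone (ortho hindrance, ortho and para methoxy donation) should secure it. The two phenols of 10 are symmetry-equivalent, so only one flavone can form and the 5-OH/7-OMe pattern needs no protecting group.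

Step 5
Reactants: 11 5-hydroxy-7-methoxy-2-(2,3,4-trimethoxyphenyl)-4H-chromen-4-one
Product: 13 5,8-dihydroxy-7-methoxy-2-(2,3,4-trimethoxyphenyl)-4H-chromen-4-one, via aryl sulfate 12 (not isolated)
Conditions: K2S2O8, aq KOH, pyridine, 0 °C to rt; acidify, remove unreacted 11; then HCl (pH 1), 90 °C, N2
Reagents that add atoms: potassium peroxydisulfate, [K+].[K+].[O-]S(=O)(=O)OOS(=O)(=O)[O-] (supplies the C8 oxygen; its sulfate group and potassium are carried only by intermediate 12)
Why: Elbs persulfate oxidation: the 5-phenoxide attacks a peroxide oxygen of peroxydisulfate through its para carbon C8 to give the water-soluble aryl sulfate, which acid hydrolyses to the quinol; ring B has no free phenol and should not react, and ortho attack at C6 is the minor mode of this reaction.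

Step 6
Reactants: 13 5,8-dihydroxy-7-methoxy-2-(2,3,4-trimethoxyphenyl)-4H-chromen-4-one
Product: 14 serpyllin, 5-hydroxy-7,8-dimethoxy-2-(2,3,4-trimethoxyphenyl)-4H-chromen-4-one
Conditions: Me2SO4 (1.05 equiv), K2CO3, acetone, reflux, N2
Reagents that add atoms: dimethyl sulfate, COS(=O)(=O)OC
Why: Williamson O-methylation under weak base; the 5-OH is locked in the hydrogen bond to the C4 carbonyl and is much less nucleophilic, so one equivalent of reagent should alkylate only the 8-OH, the classical selective methylation of 5-hydroxyflavones.

## Compound list

1 | 2,3,4-trimethoxybenzoic acid | COc1ccc(C(=O)O)c(OC)c1OC | starting material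
2 | (1H-imidazol-1-yl)(2,3,4-trimethoxyphenyl)methanone | COc1ccc(C(=O)n2ccnc2)c(OC)c1OC | intermediate
3 | N,2,3,4-tetramethoxy-N-methylbenzamide | CON(C)C(=O)c1ccc(OC)c(OC)c1OC | intermediate
4 | 4-methoxy-6-methyl-2H-pyran-2-one | COC1=CC(=O)OC(C)=C1 | starting material
5 | lithium (4-methoxy-2-oxo-2H-pyran-6-yl)methanide | [Li+].[CH2-]C1=CC(OC)=CC(=O)O1 | intermediate
6 | 4-methoxy-6-(2-oxopropyl)-2H-pyran-2-one | CC(=O)CC1=CC(OC)=CC(=O)O1 | intermediate
7 | dilithium 1-(4-methoxy-2-oxo-2H-pyran-6-yl)-2-oxopropane-1,3-diide | [Li+].[Li+].[CH2-]C(=O)[CH-]C1=CC(OC)=CC(=O)O1 | intermediate
8 | 4-methoxy-6-[2,4-dioxo-4-(2,3,4-trimethoxyphenyl)butyl]-2H-pyran-2-one | COC1=CC(=O)OC(CC(=O)CC(=O)c2ccc(OC)c(OC)c2OC)=C1 | intermediate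
9 | methyl (2E)-3-methoxy-5,7,9-trioxo-9-(2,3,4-trimethoxyphenyl)non-2-enoate | COC(=O)/C=C(\CC(=O)CC(=O)CC(=O)c1ccc(OC)c(OC)c1OC)OC | intermediate
10 | 1-(2,6-dihydroxy-4-methoxyphenyl)-3-(2,3,4-trimethoxyphenyl)propane-1,3-dione | COc1cc(O)c(C(=O)CC(=O)c2ccc(OC)c(OC)c2OC)c(O)c1 | intermediate
11 | 5-hydroxy-7-methoxy-2-(2,3,4-trimethoxyphenyl)-4H-chromen-4-one | COc1cc(O)c2c(c1)oc(-c1ccc(OC)c(OC)c1OC)cc2=O | intermediate
12 | potassium 5-hydroxy-7-methoxy-4-oxo-2-(2,3,4-trimethoxyphenyl)-4H-chromen-8-yl sulfate | [K+].COc1cc(O)c2c(c1OS(=O)(=O)[O-])oc(-c1ccc(OC)c(OC)c1OC)cc2=O | intermediate
13 | 5,8-dihydroxy-7-methoxy-2-(2,3,4-trimethoxyphenyl)-4H-chromen-4-one | COc1cc(O)c2c(c1O)oc(-c1ccc(OC)c(OC)c1OC)cc2=O | intermediate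
14 | serpyllin, 5-hydroxy-7,8-dimethoxy-2-(2,3,4-trimethoxyphenyl)-4H-chromen-4-one | COc1ccc(-c2cc(=O)c3c(O)cc(OC)c(OC)c3o2)c(OC)c1OC | target

## Step count and least certain steps

Total step count: 6. Longest linear sequence: 5 steps (4 to 14 through steps 2 to 6); step 1 is a one-step branch that supplies 3.

Step 4 (key step). The chain may fold in the wrong mode: aldol closure of C6 onto the aryl ketone, or addition–elimination of C3 at C7 with loss of the enol-ether methoxy group. Both are six-membered closures of the same chain, and only chelation and acceptor quality separate them from the Claisen path. Retro-Claisen methanolysis of the triketone chain in hot methoxide is a further drain.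
Fallback, setting out from 6 and rejoining at 10: Mg(OMe)2 in refluxing methanol should fold the simpler pyranone 6, which is the precedented case and has no aryl ketone to compete, into 1-(2,6-dihydroxy-4-methoxyphenyl)ethanone F1. Acid 1 would be converted with (COCl)2 and catalytic DMF into 2,3,4-trimethoxybenzoyl chloride F2. Treatment of F1 with LiN(SiMe3)2 (4 equiv, THF, −78 °C) and then F2 should aroylate the lithium enolate at carbon and give 10, which the acid stage of step 4 cyclises to 11. Ring B is thus attached after the folding instead of before it.

Step 5. Low conversion with oxidative degradation is the usual course of an Elbs reaction. The quinol formed is more easily oxidised than the starting phenol, some attack occurs ortho at C6, and prolonged alkali can open ring C.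
Fallback, setting out from 11 and rejoining at 14 (step 6 is bypassed): benzylation of the 5-OH (BnBr, K2CO3, DMF, 80 °C) should give 5-(benzyloxy)-7-methoxy-2-(2,3,4-trimethoxyphenyl)-4H-chromen-4-one F3. With the chelated phenol capped, iodination (N-iodosuccinimide, catalytic CF3CO2H, MeCN) is expected at C8, giving 5-(benzyloxy)-8-iodo-7-methoxy-2-(2,3,4-trimethoxyphenyl)-4H-chromen-4-one F4. Ullmann-type methoxylation (NaOMe, catalytic CuI, MeOH/DMF, 110 °C) should give 5-(benzyloxy)-7,8-dimethoxy-2-(2,3,4-trimethoxyphenyl)-4H-chromen-4-one F5, and hydrogenolysis (H2, palladium on carbon, EtOAc) should release 14. The weak point of this detour is competing iodination at C5' of ring B, which is why it is held in reserve.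

Step 3. The second deprotonation may be incomplete, or acylation by the hindered, electron-rich amide may be slow enough for the dianion to decompose or to attack a pyranone ring. The product triketone may also cyclodehydrate or fold during an acidic or slow work-up.
Fallback, setting out from 6 (through 7) and rejoining at 8: the dianion would be trapped at −78 °C with commercial 2,3,4-trimethoxybenzaldehyde, a far faster electrophile, to give the aldol 6-[4-hydroxy-2-oxo-4-(2,3,4-trimethoxyphenyl)butyl]-4-methoxy-2H-pyran-2-one F6 as a racemate. Dess–Martin periodinane in CH2Cl2 would oxidise it to 8. The carbon–carbon bond is thus made at the alcohol oxidation level and adjusted afterwards.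

Step 6. Chemoselectivity may be lost through methylation of the 5-OH as well, or the quinol may be oxidised by air under basic conditions before it is alkylated.
Fallback, setting out from 13 and rejoining at 14: exhaustive methylation (excess Me2SO4, K2CO3, acetone, reflux) would give 5,7,8-trimethoxy-2-(2,3,4-trimethoxyphenyl)-4H-chromen-4-one F7. BCl3 in CH2Cl2 at −20 to 0 °C would then remove only the 5-O-methyl group, through the boron chelate with the C4 carbonyl. Selective alkylation is thus replaced by selective dealkylation.

## Further compounds

F1 | step 4 | 1-(2,6-dihydroxy-4-methoxyphenyl)ethanone | CC(=O)c1c(O)cc(OC)cc1O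
F2 | step 4 | 2,3,4-trimethoxybenzoyl chloride | COc1ccc(C(Cl)=O)c(OC)c1OC
F3 | step 5 | 5-(benzyloxy)-7-methoxy-2-(2,3,4-trimethoxyphenyl)-4H-chromen-4-one | COc1cc(OCc2ccccc2)c2c(c1)oc(-c1ccc(OC)c(OC)c1OC)cc2=O
F4 | step 5 | 5-(benzyloxy)-8-iodo-7-methoxy-2-(2,3,4-trimethoxyphenyl)-4H-chromen-4-one | COc1cc(OCc2ccccc2)c2c(c1I)oc(-c1ccc(OC)c(OC)c1OC)cc2=O
F5 | step 5 | 5-(benzyloxy)-7,8-dimethoxy-2-(2,3,4-trimethoxyphenyl)-4H-chromen-4-one | COc1cc(OCc2ccccc2)c2c(c1OC)oc(-c1ccc(OC)c(OC)c1OC)cc2=O
F6 | step 3 | 6-[4-hydroxy-2-oxo-4-(2,3,4-trimethoxyphenyl)butyl]-4-methoxy-2H-pyran-2-one (racemic) | COC1=CC(=O)OC(CC(=O)CC(O)c2ccc(OC)c(OC)c2OC)=C1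
F7 | step 6 | 5,7,8-trimethoxy-2-(2,3,4-trimethoxyphenyl)-4H-chromen-4-one | COc1ccc(-c2cc(=O)c3c(OC)cc(OC)c(OC)c3o2)c(OC)c1OC
A1 | alternative 1 | 4,6,7-trimethoxy-2-(2,3,4-trimethoxyphenyl)-1-benzofuran-3(2H)-one (racemic) | COc1ccc(C2Oc3c(OC)c(OC)cc(OC)c3C2=O)c(OC)c1OC
A2 | alternative 1 | 3-[(tert-butyldimethylsilyl)oxy]-4,6,7-trimethoxy-2-(2,3,4-trimethoxyphenyl)-1-benzofuran | COc1ccc(-c2oc3c(OC)c(OC)cc(OC)c3c2O[Si](C)(C)C(C)(C)C)c(OC)c1OC
A3 | alternative 1 | 3-chloro-5,7,8-trimethoxy-2-(2,3,4-trimethoxyphenyl)-4H-chromen-4-one | COc1ccc(-c2oc3c(OC)c(OC)cc(OC)c3c(=O)c2Cl)c(OC)c1OC
A4 | alternative 2 | 4-chloro-2,3-dimethoxycyclobut-2-en-1-one (racemic) | COC1=C(OC)C(Cl)C1=O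
A5 | alternative 2 | 5,7,8-trimethoxy-2-[(E)-2-(tributylstannyl)ethenyl]-4H-chromen-4-one | CCCC[Sn](CCCC)(CCCC)/C=C/c1cc(=O)c2c(OC)cc(OC)c(OC)c2o1
A6 | alternative 2 | 2-(2-hydroxy-3,4-dimethoxyphenyl)-5,7,8-trimethoxy-4H-chromen-4-one | COc1ccc(-c2cc(=O)c3c(OC)cc(OC)c(OC)c3o2)c(O)c1OC
A7 | alternative 3 | 3,5-dimethoxy-2-(trimethylsilyl)phenyl trifluoromethanesulfonate | COc1cc(OC)c([Si](C)(C)C)c(OS(=O)(=O)C(F)(F)F)c1
A8 | alternative 3 | 3,5-dimethoxybenzyne (1,2-didehydro-3,5-dimethoxybenzene) | COC1=CC(OC)=CC#C1
A9 | alternative 3 | 3-(2,3,4-trimethoxyphenyl)prop-2-ynoic acid | COc1ccc(C#CC(=O)O)c(OC)c1OC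
A10 | alternative 3 | 5,7-dimethoxy-2-(2,3,4-trimethoxyphenyl)-4H-chromen-4-one | COc1cc(OC)c2c(c1)oc(-c1ccc(OC)c(OC)c1OC)cc2=O
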